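## Structural features

The target (C21H24O8) consists of two six-membered carbocycles joined through one methylene carbon. Ring A is an aromatic 1-propanoyl-2,6-dihydroxy-4-methoxybenzene that carries the bridge at C3 and its only hydrogen at C5, and ring B is the enolised 2-acetyl-4,4-dimethylcyclohexane-1,3,5-trione (acetylfilicinic acid), which carries the bridge at C6. There is no stereocentre, because the only sp3 ring carbon (C4 of ring B) bears two identical methyl groups; the molecule is achiral and only constitution has to be controlled. Ring B is a strong vinylogous acid and a β-triketone, prone to retro-Claisen loss of the acetyl group and to over-alkylation at C6. The bridge sits between two enolisable carbons and can be expelled and scrambled by retro-Michael fragmentation in hot base or acid. The real difficulty is the unsymmetrical CH2 link between two different, highly nucleophilic polycarbonyl rings, together with the regiochemistry of ring A: which oxygen is methylated, and which of the equivalent positions C3 and C5 is alkylated. The key step exploits the fact that C1 to C6 of ring A plus the propanoyl carbonyl form a 1,3,5,7-oxygenated nine-carbon chain, a tetraketide whose C3 oxygen is a methyl enol ether and whose C2 carries the bridge. This chain is stored in a 4-methoxy-6-(2-oxobutyl)-2-pyranone, so ring A can be created last by lactone opening and Claisen closure, with every substituent placed by the ring construction.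

## Logic of the disconnections

**9 to 7 (through 8).** The cut is the ring A bond between C1 (the propanoyl-bearing carbon) and C2 (the hydroxyl-bearing carbon next to the bridge carbon C3). In the reverse sense C2 returns to a lactone carbonyl bound to the oxygen on C6. The cut is made here because the oxygen pattern of ring A is that of a Claisen-folded tetraketide, and because the methoxy carbon and the bridge carbon are then already fixed as C4 and C3 of a 2-pyranone. The gain is that the aromatic ring and all its regiochemical questions disappear; 7 is an isomer of 9 and is built on a commercial heterocycle. The demand on the forward step is that lactone opening and C-acylation proceed in the presence of ring B and the bridge, and that Claisen closure beats reclosure to the pyranone.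

**7 to 6.** The cut is the bond between the exocyclic CH2 on C6 of the pyranone ring and the ketone carbon of the 2-oxobutyl chain. A 6-methyl-2-pyranone is a vinylogous ester whose methyl group can be metalated, so the propanoyl unit can come from N-methoxy-N-methylpropanamide. The gain is three carbons removed and a plain methyl group left on the heterocycle. The demand is that ring B tolerates excess amide base, which it should as its dienolate dianion.

**6 to 2 and 4.** The cut is the bond between the bridging CH2 and C6 of ring B. C6 is the only nucleophilic carbon of 4, and in 2 the bridge carbon is present as an aldehyde on a ring with no nucleophilic carbon, so electrophile and nucleophile roles cannot be exchanged and no symmetrical dimer can arise. The gain is a convergent union of two fragments of similar size, each one step from a commercial compound. The demand is that hydride transfer to the condensation product 5 outpaces addition of a second molecule of 4, and that the 4-methoxy group of 2 is not displaced.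

**2 to 1.** The cut is the C3–CHO bond. C3 is the enol-ether β-carbon of the 4-methoxy-2-pyranone and its normal site of electrophilic substitution. The gain is a commercial starting material. The demand is C3 over C5 selectivity and survival of the methyl ether under the Lewis acid.

**4 to 3.** The cuts are the two C4–CH3 bonds of ring B. Geminal C-methylation of a phloroglucinol dearomatises the ring and creates the quaternary carbon in one operation. The gain is a commercial acetophenone. The demand is that alkylation stops after two methyl groups on one carbon.

## Other disconnections considered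

**Alternative 1:** (the first that comes to mind) Both bonds to the bridging CH2 are cut. The forward key step is the condensation of 1-(2,6-dihydroxy-4-methoxyphenyl)propan-1-one A1 and 4 with formaldehyde. A two-stage variant would first turn 4 into the Mannich base 2-acetyl-6-[(dimethylamino)methyl]-3,5-dihydroxy-4,4-dimethylcyclohexa-2,5-dien-1-one A2 and would then heat A2 with A1, so that loss of dimethylamine and Michael addition form the bridge.
- Both partners are carbon nucleophiles of similar reactivity toward the same methylene-trione intermediate, so symmetrical methylene-bridged dimers compete.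
- The stepwise variant does not remove this competition, because the methylene-trione released from A2 can be trapped by the ring B enolate of a second molecule of A2 as readily as by A1.
- A1 has two equivalent free positions (C3 and C5) and can be bridged twice.
- The product can re-equilibrate by bridge exchange under the conditions that form it.
- The chosen plan fixes the roles of the partners and leaves ring A with a C5–H that was never a nucleophilic site.

**Alternative 2:** The two C–CH3 bonds at C4 of ring B are cut. The forward key step is a late dearomatising geminal C-dimethylation (MeI, NaOMe) of the diarylmethane 1-[3-[(3-acetyl-2,4,6-trihydroxyphenyl)methyl]-2,6-dihydroxy-4-methoxyphenyl]propan-1-one A3 to give the target directly.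
- The free C5 of ring A in A3 lies between two oxygenated carbons and is as nucleophilic as the carbon to be methylated.
- O-methylation of the phenols and stopping at exactly two methyl groups add further selectivity demands.
- A3 itself still needs the same unsymmetrical bridge, so the hardest problem is only moved to an earlier intermediate.

**Alternative 3:** Ring B is cut at C2–C3 and C5–C6. The forward key step is a double C-acylation (Claisen then Dieckmann closure) of an α,α'-bis-enolate equivalent of 4-[2,4-bis(benzyloxy)-6-methoxy-3-propanoylphenyl]butan-2-one A4 with dimethylmalonyl dichloride. The product would be 2-{[2,4-bis(benzyloxy)-6-methoxy-3-propanoylphenyl]methyl}-3,5-dihydroxy-4,4-dimethylcyclohexa-2,5-dien-1-one A5 and the target would follow from A5 by C-acetylation of the free ring B carbon and debenzylation.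
- After the first acylation of A4 the enolised 1,3-diketone can close on the second acid chloride through oxygen (a pyrandione) as easily as through carbon.
- The propanoyl group of ring A is a third enolisable ketone that competes in the enolate chemistry.
- Protecting groups, a separate acetylation of A5 and a multistep preparation of A4 make the plan longer than the chosen one, which needs no protecting group.

Key step: step 5

Remark: ring B exists as rapidly interconverting enol tautomers; the tautomer of the target SMILES is used for every compound that contains it.

## Route

**Step 1**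
Reactants: 1 4-methoxy-6-methyl-2H-pyran-2-one
Product: 2 4-methoxy-6-methyl-2-oxo-2H-pyran-3-carbaldehyde
Conditions: Cl2CHOMe (1.5 equiv), TiCl4 (2.2 equiv), CH2Cl2, 0 °C to 25 °C; then ice-water
Reagents that add atoms: dichloromethyl methyl ether (COC(Cl)Cl); water (O)
Why: Rieche formylation: TiCl4 ionises the dichloromethyl ether to a chloro(methoxy)carbenium ion that attacks C3, the enol-ether β-carbon next to the 4-methoxy donor and the usual site of electrophilic substitution of 4-methoxy-2-pyranones; aqueous work-up hydrolyses the α-chloro ether to the aldehyde. No stereocentre is formed.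

**Step 2**
Reactants: 3 1-(2,4,6-trihydroxyphenyl)ethan-1-one
Product: 4 2-acetyl-3,5-dihydroxy-4,4-dimethylcyclohexa-2,5-dien-1-one (acetylfilicinic acid)
Conditions: NaOMe (3 equiv), MeI (2.2 equiv), MeOH, 0 °C to 25 °C; then aq. HCl
Reagents that add atoms: iodomethane (CI)
Why: Dearomatising geminal C-methylation of a phloroglucinol polyanion: after the first C-methylation the methyl-bearing enolate carbon is the most nucleophilic site and takes the second methyl group, which locks the ring as the cross-conjugated trione; limiting the methyl iodide should leave C6 free. No stereocentre, since the two methyl groups are identical.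

**Step 3**
Reactants: 2 4-methoxy-6-methyl-2-oxo-2H-pyran-3-carbaldehyde; 4 2-acetyl-3,5-dihydroxy-4,4-dimethylcyclohexa-2,5-dien-1-one
Product: 6 2-acetyl-3,5-dihydroxy-6-[(4-methoxy-6-methyl-2-oxo-2H-pyran-3-yl)methyl]-4,4-dimethylcyclohexa-2,5-dien-1-one, via alkylidene trione 5 (not isolated)
Conditions: Hantzsch ester (diethyl 2,6-dimethyl-1,4-dihydropyridine-3,5-dicarboxylate, 1.1 equiv), L-proline (10 mol %), CH2Cl2, 25 °C
Reagents that add atoms: none
Why: Three-component reductive alkylation of a cyclic 1,3-dione: Knoevenagel condensation of C6 of 4, its only free ring carbon, with the aldehyde of 2 gives the electron-poor alkylidene trione 5, which should accept hydride at the exocyclic carbon from the dihydropyridine faster than it adds a second molecule of 4. The roles of electrophile (2) and nucleophile (4) are fixed, so no symmetrical dimer can form; no stereocentre is created.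

**Step 4**
Reactants: 6 2-acetyl-3,5-dihydroxy-6-[(4-methoxy-6-methyl-2-oxo-2H-pyran-3-yl)methyl]-4,4-dimethylcyclohexa-2,5-dien-1-one
Product: 7 2-acetyl-3,5-dihydroxy-6-{[4-methoxy-2-oxo-6-(2-oxobutyl)-2H-pyran-3-yl]methyl}-4,4-dimethylcyclohexa-2,5-dien-1-one
Conditions: LiN(iPr)2 (3.3 equiv), THF–DMPU, −78 °C; then EtC(O)N(OMe)Me (1.3 equiv), −78 °C to −20 °C; then 1 M HCl
Reagents that add atoms: N-methoxy-N-methylpropanamide (CCC(=O)N(C)OC)
Why: Lateral metalation and acylation of a 6-methyl-2-pyranone: two equivalents of amide base turn ring B into its dilithium dienolate, which is inert to further base and to the acyl donor, and the third removes a proton from the 6-methyl group (C3 is blocked). The N-methoxy-N-methyl amide gives a chelated tetrahedral adduct that releases the ketone only on work-up, so neither second addition nor proton quench by the product should interfere.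

**Step 5**
Reactants: 7 2-acetyl-3,5-dihydroxy-6-{[4-methoxy-2-oxo-6-(2-oxobutyl)-2H-pyran-3-yl]methyl}-4,4-dimethylcyclohexa-2,5-dien-1-one
Product: 9 1-[3-[(5-acetyl-2,4-dihydroxy-3,3-dimethyl-6-oxocyclohexa-1,4-dien-1-yl)methyl]-2,6-dihydroxy-4-methoxyphenyl]propan-1-one (target), via ring-opened methyl ester 8 (not isolated)
Conditions: Mg(OMe)2 (6 equiv), MeOH, 65 °C; then cold 1 M HCl
Reagents that add atoms: none
Why: The step is the base-induced ring transformation of a 6-(2-oxoalkyl)-2-pyranone into an acylphloroglucinol (lactone methanolysis, then Claisen condensation), the laboratory counterpart of the Claisen folding of a tetraketide. Mg(OMe)2 first converts ring B and the side-chain methylene into magnesium enolates; methoxide then adds to the lactone carbonyl C2 and the C2–O1 bond breaks, giving the magnesium chelate of the 3-methoxy-5,7-dioxo ester 8. Because the C2=C3 double bond of 8 is inherited from the pyranone ring, the ester carbon and C4 are cis (E alkene) and the chain is held in the folded shape needed for closure. The C6 carbanion of the magnesium-chelated 5,7-diketone attacks the ester carbonyl (6-exo-trig, forming the C1–C6 bond of the chain), methoxide is lost and two enolisations give aromatic ring A, which makes the sequence irreversible. The selectivity needed is Claisen closure (C6 to C1) over aldol closure (C2 to C7); C2 is a fully substituted sp2 carbon of a β-methoxyacrylate and cannot act as an aldol donor, and an aldol product could not aromatise. Regiochemistry is fixed by the precursor: chain C3 with its methoxy group becomes C4 of ring A (para to the propanoyl group), the bridge-bearing C2 becomes C3, the pyranone C5–H becomes the lone C5–H, and the lactone carbonyl oxygen and ring oxygen become the two phenols. Ring B should survive as its magnesium enolate, the form in which such triketones are made and handled in alkoxide media. No stereocentre is formed, and the net change from 7 to 9 is an isomerisation.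

## Compound list

1 | 4-methoxy-6-methyl-2H-pyran-2-one | COC1=CC(=O)OC(C)=C1 | starting material
2 | 4-methoxy-6-methyl-2-oxo-2H-pyran-3-carbaldehyde | COC1=C(C=O)C(=O)OC(C)=C1 | intermediate
3 | 1-(2,4,6-trihydroxyphenyl)ethan-1-one | CC(=O)c1c(O)cc(O)cc1O | starting material
4 | 2-acetyl-3,5-dihydroxy-4,4-dimethylcyclohexa-2,5-dien-1-one (acetylfilicinic acid) | CC(=O)C1=C(O)C(C)(C)C(O)=CC1=O | intermediate
5 | 2-acetyl-3-hydroxy-6-[(4-methoxy-6-methyl-2-oxo-2H-pyran-3-yl)methylidene]-4,4-dimethylcyclohex-2-ene-1,5-dione (alkene geometry not controlled, both isomers give 6) | COC1=C(C=C2C(=O)C(C(C)=O)=C(O)C(C)(C)C2=O)C(=O)OC(C)=C1 | intermediate (not isolated)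
6 | 2-acetyl-3,5-dihydroxy-6-[(4-methoxy-6-methyl-2-oxo-2H-pyran-3-yl)methyl]-4,4-dimethylcyclohexa-2,5-dien-1-one | COC1=C(CC2=C(O)C(C)(C)C(O)=C(C(C)=O)C2=O)C(=O)OC(C)=C1 | intermediate
7 | 2-acetyl-3,5-dihydroxy-6-{[4-methoxy-2-oxo-6-(2-oxobutyl)-2H-pyran-3-yl]methyl}-4,4-dimethylcyclohexa-2,5-dien-1-one | CCC(=O)CC1=CC(OC)=C(CC2=C(O)C(C)(C)C(O)=C(C(C)=O)C2=O)C(=O)O1 | intermediate
8 | methyl (2E)-2-[(5-acetyl-2,4-dihydroxy-3,3-dimethyl-6-oxocyclohexa-1,4-dien-1-yl)methyl]-3-methoxy-5,7-dioxonon-2-enoate (present as its magnesium enolate) | CCC(=O)CC(=O)C/C(OC)=C(/CC1=C(O)C(C)(C)C(O)=C(C(C)=O)C1=O)C(=O)OC | intermediate (not isolated)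
9 | 1-[3-[(5-acetyl-2,4-dihydroxy-3,3-dimethyl-6-oxocyclohexa-1,4-dien-1-yl)methyl]-2,6-dihydroxy-4-methoxyphenyl]propan-1-one | CCC(=O)c1c(O)cc(OC)c(CC2=C(O)C(C)(C)C(O)=C(C(C)=O)C2=O)c1O | target

## Step count and least certain steps

Total step count: 5. Longest linear sequence: 4 steps (1 to 2 to 6 to 7 to 9); the branch 3 to 4 joins at step 3.

**Step 5 (key step).** Claisen closure onto the α-substituted, β-methoxy-deactivated ester may be slower than reclosure of the open chain to the pyranone. Once ring A exists, its phenoxide may expel ring B by retro-Michael fragmentation, so the bridge could be redistributed. A ring B enolate oxygen may also displace the 4-methoxy group of the pyranone intramolecularly. Fallback (sets out from 2, returns at 9): bridge formation and aromatisation change places. Compound 2 is acetalised (HC(OMe)3, TsOH, MeOH) to 3-(dimethoxymethyl)-4-methoxy-6-methyl-2H-pyran-2-one F1. Lateral acylation (LiN(iPr)2, then N-methoxy-N-methylpropanamide) gives 3-(dimethoxymethyl)-4-methoxy-6-(2-oxobutyl)-2H-pyran-2-one F2. Mg(OMe)2 in MeOH performs the same ring transformation on this substrate, which lacks ring B, to give 1-[3-(dimethoxymethyl)-2,6-dihydroxy-4-methoxyphenyl]propan-1-one F3. Dilute acid hydrolyses the acetal to 2,4-dihydroxy-6-methoxy-3-propanoylbenzaldehyde F4. Reductive alkylation of 4 with this aldehyde (Hantzsch ester, L-proline) then gives 9.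

**Step 4.** Aggregation or poor solubility of the trilithiated species may leave the 6-methyl group incompletely metalated. Competing deprotonation of the ring B acetyl group would send the acyl donor to the wrong carbon. Fallback (sets out from 2, returns at 7): the ketone is installed before ring B is present. Compound 2 is converted as above into 3-(dimethoxymethyl)-4-methoxy-6-methyl-2H-pyran-2-one F1 and then into 3-(dimethoxymethyl)-4-methoxy-6-(2-oxobutyl)-2H-pyran-2-one F2. Aqueous HCl in THF frees 4-methoxy-2-oxo-6-(2-oxobutyl)-2H-pyran-3-carbaldehyde F5. This aldehyde is joined to 4 under the conditions of step 3 to give 7.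

**Step 3.** The proline nitrogen or the enol of 4 may add to C4 of 2 and eliminate methoxide instead of condensing at the aldehyde. A second molecule of 4 may add to 5 before hydride transfer. Fallback (sets out from 2, returns at 6): the bridge is made by substitution, not condensation. Compound 2 is reduced (NaBH4, CeCl3·7H2O, MeOH) to 3-(hydroxymethyl)-4-methoxy-6-methyl-2H-pyran-2-one F6. PBr3 gives 3-(bromomethyl)-4-methoxy-6-methyl-2H-pyran-2-one F7. C-alkylation of the monopotassium salt of 4 (K2CO3, aqueous MeOH) with this bromide gives 6.

**Step 1.** Electrophilic attack may occur at C5 instead of C3. TiCl4 may cleave the 4-methyl ether once the chelating 3-formyl group is in place. Fallback (sets out from 1, returns at 2): the aldehyde carbon is brought in by cross-coupling. N-bromosuccinimide converts 1 into 3-bromo-4-methoxy-6-methyl-2H-pyran-2-one F8. Suzuki–Miyaura coupling with CH2=CHBF3K (PdCl2(dppf), Cs2CO3) gives 3-ethenyl-4-methoxy-6-methyl-2H-pyran-2-one F9. Oxidative cleavage of the vinyl group (OsO4 catalytic, NaIO4) gives 2.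

## Further compounds

F1 | step 5 | 3-(dimethoxymethyl)-4-methoxy-6-methyl-2H-pyran-2-one | COC1=C(C(OC)OC)C(=O)OC(C)=C1
F2 | step 5 | 3-(dimethoxymethyl)-4-methoxy-6-(2-oxobutyl)-2H-pyran-2-one | CCC(=O)CC1=CC(OC)=C(C(OC)OC)C(=O)O1
F3 | step 5 | 1-[3-(dimethoxymethyl)-2,6-dihydroxy-4-methoxyphenyl]propan-1-one | CCC(=O)c1c(O)cc(OC)c(C(OC)OC)c1O
F4 | step 5 | 2,4-dihydroxy-6-methoxy-3-propanoylbenzaldehyde | CCC(=O)c1c(O)cc(OC)c(C=O)c1O
F5 | step 4 | 4-methoxy-2-oxo-6-(2-oxobutyl)-2H-pyran-3-carbaldehyde | CCC(=O)CC1=CC(OC)=C(C=O)C(=O)O1
F6 | step 3 | 3-(hydroxymethyl)-4-methoxy-6-methyl-2H-pyran-2-one | COC1=C(CO)C(=O)OC(C)=C1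
F7 | step 3 | 3-(bromomethyl)-4-methoxy-6-methyl-2H-pyran-2-one | COC1=C(CBr)C(=O)OC(C)=C1
F8 | step 1 | 3-bromo-4-methoxy-6-methyl-2H-pyran-2-one | COC1=C(Br)C(=O)OC(C)=C1
F9 | step 1 | 3-ethenyl-4-methoxy-6-methyl-2H-pyran-2-one | COC1=C(C=C)C(=O)OC(C)=C1
A1 | alternative 1 | 1-(2,6-dihydroxy-4-methoxyphenyl)propan-1-one | CCC(=O)c1c(O)cc(OC)cc1O
A2 | alternative 1 | 2-acetyl-6-[(dimethylamino)methyl]-3,5-dihydroxy-4,4-dimethylcyclohexa-2,5-dien-1-one | CC(=O)C1=C(O)C(C)(C)C(O)=C(CN(C)C)C1=O
A3 | alternative 2 | 1-[3-[(3-acetyl-2,4,6-trihydroxyphenyl)methyl]-2,6-dihydroxy-4-methoxyphenyl]propan-1-one | CCC(=O)c1c(O)cc(OC)c(Cc2c(O)cc(O)c(C(C)=O)c2O)c1O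
A4 | alternative 3 | 4-[2,4-bis(benzyloxy)-6-methoxy-3-propanoylphenyl]butan-2-one | CCC(=O)c1c(OCc2ccccc2)cc(OC)c(CCC(C)=O)c1OCc1ccccc1
A5 | alternative 3 | 2-{[2,4-bis(benzyloxy)-6-methoxy-3-propanoylphenyl]methyl}-3,5-dihydroxy-4,4-dimethylcyclohexa-2,5-dien-1-one | CCC(=O)c1c(OCc2ccccc2)cc(OC)c(CC2=C(O)C(C)(C)C(O)=CC2=O)c1OCc1ccccc1
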